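**Assumption:** the target is made as drawn, as the free hydrogen sulfate, released from its sodium salt in the last step. The sense of induction of the ligand in step 7 cannot be predicted. Both antipodes are accessible, and the one that gives the (S)-flavanone is used ((S,S) is written).

## Retrosynthetic overview
1. The target comes from hydride reduction of a C3 methyl ester and an aryl pivalate. The side-chain OH is sulfated beforehand, while it is the only free hydroxyl.
2. The trans-2-aryl-2,3-dihydrobenzofuran-3-carboxylate comes from oxidative ring contraction of an (S)-flavanone: ring A carbon C4a shifts from C4 to C3, and C2 controls C3.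
3. The (S)-flavanone comes from an enantioselective reductive conjugate arylation of a 6,8-disubstituted chromone with an aryl bromide.
4. The chromone comes from dihydroconiferyl alcohol by Fries rearrangement and enaminone annulation. Both arenes derive from 4-bromoguaiacol (from catechol), and the side chain from allyl alcohol.
5. Ring order: the benzene rings A and B are bought as catechol, the pyranone ring is built next, and it is then contracted to the dihydrofuran ring.

## Route

**Step 1**
Reactants: 1 catechol
Product: 2 guaiacol (2-methoxyphenol)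
Conditions: MeI (0.9 equiv), K2CO3 (1 equiv), acetone, reflux
Reagents that add atoms: iodomethane, CI
Why: Williamson ether synthesis, in which catechol in slight excess is alkylated only as its more acidic, hydrogen-bonded monoanion and the leftover catechol is washed out with water.

**Step 2**
Reactants: 2 guaiacol
Product: 3 4-bromo-2-methoxyphenol
Conditions: NBS (1.0 equiv), MeCN, 0 °C to 25 °C
Reagents that add atoms: N-bromosuccinimide, O=C1CCC(=O)N1Br
Why: Electrophilic aromatic bromination, in which the free OH is the strongest director and NBS in MeCN takes its open para position.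

**Step 3**
Reactants: 3 4-bromo-2-methoxyphenol; 4 allyl alcohol
Product: 6 dihydroconiferyl alcohol [4-(3-hydroxypropyl)-2-methoxyphenol], via 3-(4-hydroxy-3-methoxyphenyl)propanal 5 (not isolated)
Conditions: Pd(OAc)2 (2 mol%), Bu4NCl, NaHCO3, DMF, 90 °C; then NaBH4, MeOH, 0 °C
Reagents that add atoms: none
Why: Heck reaction of allyl alcohol, in which aryl insertion at the terminal carbon and β-hydride elimination towards the carbinol give the enol and hence aldehyde 5, which NaBH4 reduces in the same flask.

**Step 4**
Reactants: 6 dihydroconiferyl alcohol; 7 acetic anhydride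
Product: 9 3-(3-acetyl-4-hydroxy-5-methoxyphenyl)propyl acetate, via 3-(4-acetoxy-3-methoxyphenyl)propyl acetate 8 (not isolated)
Conditions: 7 (2.3 equiv), DMAP (2 mol%), 40 °C, volatiles stripped; then TiCl4 (3 equiv), ClCH2CH2Cl, 80 °C; aq HCl work-up
Reagents that add atoms: none
Why: O-acetylation followed by a Fries rearrangement, in which the titanium phenolate holds the acyl donor next to the only free ortho position (para is blocked), the product is locked as its chelate, and the alkyl acetate stays on as a cost-free mask for the side-chain OH.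

**Step 5**
Reactants: 9 3-(3-acetyl-4-hydroxy-5-methoxyphenyl)propyl acetate; 10 N,N-dimethylformamide dimethyl acetal
Product: 12 3-(8-methoxy-4-oxo-4H-chromen-6-yl)propyl acetate, via (E)-enaminone 11 (not isolated)
Conditions: 10 (2 equiv), toluene, 100 °C, volatiles stripped; then AcOH, 90 °C
Reagents that add atoms: none
Why: Enaminone condensation of the methyl ketone with the amide acetal, then acid-induced conjugate addition of the phenol OH and loss of Me2NH, which is the standard chromone synthesis.

**Step 6**
Reactants: 3 4-bromo-2-methoxyphenol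
Product: 13 4-bromo-2-methoxyphenyl pivalate
Conditions: PivCl (1.1 equiv), K2CO3, acetone, 25 °C
Reagents that add atoms: pivaloyl chloride, CC(C)(C)C(=O)Cl
Why: O-acylation of the phenoxide, giving a pivalate that survives steps 7 to 9, lowers the donor power of ring B so that it neither migrates nor is oxidised in step 8, and is cleaved in step 10 without a separate deprotection.

**Step 7**
Reactants: 12 3-(8-methoxy-4-oxo-4H-chromen-6-yl)propyl acetate; 13 4-bromo-2-methoxyphenyl pivalate
Product: 15 4-[(2S)-6-(3-acetoxypropyl)-8-methoxy-4-oxochroman-2-yl]-2-methoxyphenyl pivalate, via (S)-triethylsilyl enol ether 14 (not isolated)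
Conditions: NiBr2(dme) (10 mol%), (4S,4'S)-4,4'-diisopropyl-4,4',5,5'-tetrahydro-2,2'-bioxazole (iPr-BiOX, 12 mol%), Mn powder (2 equiv), Et3SiCl (1.5 equiv), DMF, 25 °C; then 1 M HCl, THF, 0 °C; recrystallise to raise ee
Reagents that add atoms: chlorotriethylsilane, CC[Si](Cl)(CC)CC (its silyl group stands only in 14)
Why: Proposed new method: an enantioselective nickel-catalysed reductive conjugate arylation of a chromone, in which zerovalent nickel bound to C2=C3 is silylated at the carbonyl oxygen by Et3SiCl to give an η3-(4-silyloxychromenyl)nickel species, Mn reduces it, the aryl bromide adds oxidatively, and C–C reductive elimination at the oxygen-bearing allyl terminus C2 gives 14, with the face chosen by the isopropyl groups of the bioxazoline, which sit next to nickel as the methyl groups of neocuproine do in the racemic parent reaction; the closest known reaction types are the racemic Ni/Mn/chlorosilane reductive conjugate addition of aryl halides to enones and the asymmetric Pd- or Rh-catalysed conjugate addition of arylboronic acids to chromones; this step forms the C2–aryl bond and sets the C2 stereocentre.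

**Step 8**
Reactants: 15 (S)-flavanone
Product: 19 methyl (2S,3S)-5-(3-hydroxypropyl)-7-methoxy-2-[3-methoxy-4-(pivaloyloxy)phenyl]-2,3-dihydrobenzofuran-3-carboxylate, via methyl enol ether 16 (not isolated), via trans-C3 iodane ketal 17 (not isolated), via ring-contracted acetate 18 (not isolated)
Conditions: PhI(OAc)2 (1.2 equiv), conc. H2SO4 (1 equiv), HC(OMe)3, 20 °C; then H2O (destroys HC(OMe)3), MeOH, 45 °C
Reagents that add atoms: trimethyl orthoformate, COC(OC)OC; methanol, CO; (diacetoxyiodo)benzene, CC(=O)OI(OC(C)=O)c1ccccc1 (its atoms stand only in 17)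
Why: Oxidative ring contraction of a flavanone by a trivalent iodine reagent (semipinacol-type 1,2-aryl shift), in which acid and orthoformate give enol ether 16, the iodane adds to C3 anti to the equatorial C2 aryl group and MeOH adds to C4 (17), and the C4–C4a bond lies antiperiplanar to the equatorial C3–I bond, so ring A carbon C4a moves from C4 to C3 with inversion as PhI leaves; this turns the six-membered ring into the five-membered one, leaves C2 untouched and sets C3 trans (2S,3S), the acylated ring B is too poor a migrating group to give the isoflavone, and the acidic methanol then cleaves only the unhindered primary acetate.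

**Step 9**
Reactants: 19 hydroxy ester
Product: 20 sodium 3-[(2S,3S)-3-(methoxycarbonyl)-7-methoxy-2-[3-methoxy-4-(pivaloyloxy)phenyl]-2,3-dihydrobenzofuran-5-yl]propyl sulfate
Conditions: SO3·pyridine (2.5 equiv), pyridine, 25 °C; then aq NaHCO3; C18 filtration
Reagents that add atoms: sulfur trioxide pyridine complex, O=S(=O)=O.c1ccncc1; sodium hydrogen carbonate, [Na+].OC([O-])=O
Why: O-sulfation with SO3·pyridine, which is selective because the side-chain OH is the only free hydroxyl (the phenol is a pivalate and the future C3 CH2OH is still an ester).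

**Step 10**
Reactants: 20 sodium sulfate ester
Product: 21 3-[(2S,3R)-2-(4-hydroxy-3-methoxyphenyl)-3-(hydroxymethyl)-7-methoxy-2,3-dihydrobenzofuran-5-yl]propyl hydrogen sulfate (target)
Conditions: LiBH4 (5 equiv), THF–MeOH (20:1), 0 °C to 25 °C; then 1 M HCl to pH 2, 0 °C; HP-20 desalting, MeOH elution, lyophilise
Reagents that add atoms: none
Why: Ester reduction with LiBH4, in which hydride converts the methyl ester to CH2OH and cleaves the aryl pivalate, the anionic sulfate monoester is too poor an electrophile to react (hydride opening of cyclic sulfates likewise stops at the monoester), no stereocentre is touched (the C3 descriptor changes from S to R only by priority), and cold dilute acid gives the free hydrogen sulfate.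

## Compound list
1 | catechol (benzene-1,2-diol) | Oc1ccccc1O | starting material
2 | guaiacol (2-methoxyphenol) | COc1ccccc1O | intermediate
3 | 4-bromo-2-methoxyphenol | COc1cc(Br)ccc1O | intermediate
4 | allyl alcohol | C=CCO | starting material
5 | 3-(4-hydroxy-3-methoxyphenyl)propanal | COc1cc(CCC=O)ccc1O | intermediate
6 | dihydroconiferyl alcohol, 4-(3-hydroxypropyl)-2-methoxyphenol | COc1cc(CCCO)ccc1O | intermediate
7 | acetic anhydride | CC(=O)OC(C)=O | starting material
8 | 3-(4-acetoxy-3-methoxyphenyl)propyl acetate | COc1cc(CCCOC(C)=O)ccc1OC(C)=O | intermediate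
9 | 3-(3-acetyl-4-hydroxy-5-methoxyphenyl)propyl acetate | COc1cc(CCCOC(C)=O)cc(C(C)=O)c1O | intermediate
10 | N,N-dimethylformamide dimethyl acetal | COC(OC)N(C)C | starting material
11 | 3-{3-[(E)-3-(dimethylamino)acryloyl]-4-hydroxy-5-methoxyphenyl}propyl acetate | COc1cc(CCCOC(C)=O)cc(C(=O)/C=C/N(C)C)c1O | intermediate
12 | 3-(8-methoxy-4-oxo-4H-chromen-6-yl)propyl acetate | COc1cc(CCCOC(C)=O)cc2c(=O)ccoc12 | intermediate
13 | 4-bromo-2-methoxyphenyl pivalate | COc1cc(Br)ccc1OC(=O)C(C)(C)C | intermediate
14 | 4-[(2S)-6-(3-acetoxypropyl)-8-methoxy-4-(triethylsilyloxy)-2H-chromen-2-yl]-2-methoxyphenyl pivalate | COc1cc([C@H]2Oc3c(OC)cc(CCCOC(C)=O)cc3C(O[Si](CC)(CC)CC)=C2)ccc1OC(=O)C(C)(C)C | intermediate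
15 | 4-[(2S)-6-(3-acetoxypropyl)-8-methoxy-4-oxochroman-2-yl]-2-methoxyphenyl pivalate | COc1cc([C@H]2Oc3c(OC)cc(CCCOC(C)=O)cc3C(=O)C2)ccc1OC(=O)C(C)(C)C | intermediate
16 | 4-[(2S)-6-(3-acetoxypropyl)-4,8-dimethoxy-2H-chromen-2-yl]-2-methoxyphenyl pivalate | COc1cc([C@H]2Oc3c(OC)cc(CCCOC(C)=O)cc3C(OC)=C2)ccc1OC(=O)C(C)(C)C | intermediate
17 | 4-[(2R,3R)-3-[acetoxy(phenyl)-λ3-iodanyl]-6-(3-acetoxypropyl)-4,4,8-trimethoxychroman-2-yl]-2-methoxyphenyl pivalate (2,3-trans) | COc1cc([C@H]2Oc3c(OC)cc(CCCOC(C)=O)cc3C(OC)(OC)[C@@H]2I(OC(C)=O)c4ccccc4)ccc1OC(=O)C(C)(C)C | intermediate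
18 | methyl (2S,3S)-5-(3-acetoxypropyl)-7-methoxy-2-[3-methoxy-4-(pivaloyloxy)phenyl]-2,3-dihydrobenzofuran-3-carboxylate (trans) | COc1cc([C@H]2Oc3c(OC)cc(CCCOC(C)=O)cc3[C@@H]2C(=O)OC)ccc1OC(=O)C(C)(C)C | intermediate
19 | methyl (2S,3S)-5-(3-hydroxypropyl)-7-methoxy-2-[3-methoxy-4-(pivaloyloxy)phenyl]-2,3-dihydrobenzofuran-3-carboxylate (trans) | COc1cc([C@H]2Oc3c(OC)cc(CCCO)cc3[C@@H]2C(=O)OC)ccc1OC(=O)C(C)(C)C | intermediate
20 | sodium 3-[(2S,3S)-3-(methoxycarbonyl)-7-methoxy-2-[3-methoxy-4-(pivaloyloxy)phenyl]-2,3-dihydrobenzofuran-5-yl]propyl sulfate | COc1cc([C@H]2Oc3c(OC)cc(CCCOS(=O)(=O)[O-])cc3[C@@H]2C(=O)OC)ccc1OC(=O)C(C)(C)C.[Na+] | intermediate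
21 | 3-[(2S,3R)-2-(4-hydroxy-3-methoxyphenyl)-3-(hydroxymethyl)-7-methoxy-2,3-dihydrobenzofuran-5-yl]propyl hydrogen sulfate | COc1cc([C@H]2Oc3c(OC)cc(CCCOS(=O)(=O)O)cc3[C@@H]2CO)ccc1O | target

## Step count and risks
Total steps: 10. Longest linear sequence: 9 steps (1, 2, 3, 4, 5, 7, 8, 9, 10).

**Step 4 (Fries rearrangement).**
- Risk: acylation para to the methoxy group, or loss of the methyl ether under TiCl4.
- Fallback: it sets out from 6 and returns at 9.
- NBS in MeCN at 0 °C brominates the only free position ortho to OH to give 2-bromo-4-(3-hydroxypropyl)-6-methoxyphenol F1.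
- Internal Heck arylation of n-butyl vinyl ether (Pd(OAc)2, dppp, K2CO3, DMF–H2O, 100 °C) gives the enol ether 2-(1-butoxyvinyl)-4-(3-hydroxypropyl)-6-methoxyphenol F2.
- Dilute HCl hydrolyses this to 1-[2-hydroxy-5-(3-hydroxypropyl)-3-methoxyphenyl]ethan-1-one F3.
- One equivalent of 7 in pyridine at 0 °C acetylates only the primary alcohol, because the phenol is chelated to the ketone, and gives 9.

**Step 7 (proposed new step).**
- Risk: low conversion of the vinylogous ester, biaryl formation, or low ee.
- Fallback by known chemistry: it sets out from 13 and returns at 15.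
- Palladium-catalysed borylation with B2(OH)4 (Pd(OAc)2, XPhos, KOAc, EtOH, 80 °C) gives [3-methoxy-4-(pivaloyloxy)phenyl]boronic acid F4.
- F4 is added to chromone 12 by the established asymmetric conjugate addition of arylboronic acids to chromones (Pd(OCOCF3)2 5 mol%, t-BuPyOx 6 mol%, NH4PF6, H2O, ClCH2CH2Cl, 60 °C). The ligand antipode is chosen for the (S)-product. By analogy with cyclic enones this should be the (R)-ligand.
- The medium is base-free, so it spares the pivalate and does not racemise 15.

**Step 8 (ring contraction).**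
- Risk: competing dehydrogenation to the flavone, ring B shift to the isoflavone, or simple 3-methoxylation.
- Fallback: it sets out from 15 and returns at 18. It separates the C3 activation from the shift.
- PhNMe3Br3 in THF at 0 °C gives 4-[(2R,3R)-6-(3-acetoxypropyl)-3-bromo-8-methoxy-4-oxochroman-2-yl]-2-methoxyphenyl pivalate F5 (2,3-trans).
- HC(OMe)3, MeOH and catalytic TsOH convert it to the ketal 4-[(2R,3R)-6-(3-acetoxypropyl)-3-bromo-4,4,8-trimethoxychroman-2-yl]-2-methoxyphenyl pivalate F6.
- AgBF4 in MeOH at 25 °C abstracts bromide and triggers the same 1,2-aryl shift. This is the known α-halo ketal route to 2-arylalkanoates, and it gives 18.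
- Compound 18 is then methanolysed to 19 as in step 8.

## Further compounds
F1 | step 4 | 2-bromo-4-(3-hydroxypropyl)-6-methoxyphenol | COc1cc(CCCO)cc(Br)c1O
F2 | step 4 | 2-(1-butoxyvinyl)-4-(3-hydroxypropyl)-6-methoxyphenol | COc1cc(CCCO)cc(C(=C)OCCCC)c1O
F3 | step 4 | 1-[2-hydroxy-5-(3-hydroxypropyl)-3-methoxyphenyl]ethan-1-one | COc1cc(CCCO)cc(C(C)=O)c1O
F4 | step 7 | [3-methoxy-4-(pivaloyloxy)phenyl]boronic acid | COc1cc(B(O)O)ccc1OC(=O)C(C)(C)C
F5 | step 8 | 4-[(2R,3R)-6-(3-acetoxypropyl)-3-bromo-8-methoxy-4-oxochroman-2-yl]-2-methoxyphenyl pivalate | COc1cc([C@H]2Oc3c(OC)cc(CCCOC(C)=O)cc3C(=O)[C@@H]2Br)ccc1OC(=O)C(C)(C)C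
F6 | step 8 | 4-[(2R,3R)-6-(3-acetoxypropyl)-3-bromo-4,4,8-trimethoxychroman-2-yl]-2-methoxyphenyl pivalate | COc1cc([C@H]2Oc3c(OC)cc(CCCOC(C)=O)cc3C(OC)(OC)[C@@H]2Br)ccc1OC(=O)C(C)(C)C
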